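**Retrosynthetic overview**

- The route rests on the cis pair C5 (isopropenyl) / C6 (lactone oxygen) on the cyclohexane ring C5–C10 (C10 = methyl/vinyl quaternary carbon, C9 = CH2, C8 = acyloxy CH, C7 = fusion CH; C11 = acetoxy carbon, C12 = lactone carbonyl; C4/C3 = isopropenyl carbons). This pair is the retron of γ-addition of a Z-configured 2-methylallylboronate to a C6 aldehyde.
- Ring order: the carbocycle first, by forming C5–C6 in aldehyde 31 (intramolecular allylboration); then the γ-lactone (O, C6, C7, C11, C12) by oxidising C12 and lactonising; the acetate and the 3-methylbut-3-enoate last.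
- Aldehyde 31 is disconnected at C7–C8 (Evans syn aldol of imide 23 with aldehyde 15) and at C4–C3 (Negishi coupling of a Z-alkenyl iodide with IZnCH2Bpin).
- C10 comes from a chirality-transferring Johnson–Claisen rearrangement of (R)-enynol 5, C11 from (S)-citramalic acid, and the Z-iodoalkene from a Stork–Zhao olefination.
- C12 is carried as an acetonide-protected CH2O group up to the ring closure, so that no γ-hydroxy ester can lactonise early and no β-acyloxy group can be eliminated from the aldehyde.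

Key step: step 18

Remark: the atom labels C3–C12 defined above are used for all intermediates; compounds 12, 16, 21, 29 and 40 are taken as purchased.

**Route**

Step 1
Reactants: 1 (2E)-3-methylpent-2-en-4-yn-1-ol
Product: 2 (2E)-3-methylpent-2-en-4-ynal
Conditions: MnO2 (activated, excess), CH2Cl2, rt
Reagents that add atoms: none
Why: Allylic oxidation with MnO2 is selective for the allylic carbinol and leaves the enyne and its E geometry untouched.

Step 2
Reactants: 2 (2E)-3-methylpent-2-en-4-ynal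
Product: 4 rac-(3E)-4-methylhex-3-en-5-yn-2-yl acetate, via bromomagnesium alkoxide 3 (not isolated)
Conditions: MeMgBr, THF, −78 °C; then Ac2O, −78 °C → rt
Reagents that add atoms: methylmagnesium bromide C[Mg]Br; acetic anhydride CC(=O)OC(C)=O
Why: Grignard 1,2-addition to the enal followed by acylation of the magnesium alkoxide in the same flask gives the racemic allylic acetate, whose carbinol centre is resolved in the next step.

Step 3
Reactants: 4 rac-(3E)-4-methylhex-3-en-5-yn-2-yl acetate
Product: 5 (2R,3E)-4-methylhex-3-en-5-yn-2-ol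
Conditions: Novozym 435 (immobilised Candida antarctica lipase B), n-BuOH, MTBE, 30 °C, stopped before half conversion; chromatographic separation from the unreacted (S)-acetate
Reagents that add atoms: none
Why: Lipase-catalysed kinetic resolution by transesterification, in which the enzyme cleaves the (R)-acetate of a methyl carbinol much faster than the (S)-acetate (Kazlauskas rule), should deliver the (R)-alcohol in high enantiomeric purity.

Step 4
Reactants: 5 (2R,3E)-4-methylhex-3-en-5-yn-2-ol; 6 triethyl orthoacetate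
Product: 8 ethyl (3R,4E)-3-ethynyl-3-methylhex-4-enoate, via ketene acetal 7 (not isolated)
Conditions: MeC(OEt)3 (excess), EtCO2H (cat.), 135 °C, EtOH distilled off
Reagents that add atoms: none
Why: The Johnson–Claisen rearrangement runs through a chair transition state with the carbinol methyl group equatorial, so the C9–C10 bond forms on the alkene face defined by the (R)-carbinol, its chirality is transferred to the quaternary carbon C10 and the new alkene is E.

Step 5
Reactants: 8 ethyl (3R,4E)-3-ethynyl-3-methylhex-4-enoate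
Product: 10 ethyl (3S)-3-formyl-3-methylpent-4-ynoate, via ozonide 9 (not isolated)
Conditions: O3, CH2Cl2, −78 °C, Sudan red 7B as end-point indicator; then PPh3, −78 °C → rt
Reagents that add atoms: ozone [O-][O+]=O
Why: Ozonolysis with reductive work-up cleaves the disubstituted alkene far faster than the terminal alkyne and turns C5 into the aldehyde without touching C10.

Step 6
Reactants: 10 ethyl (3S)-3-formyl-3-methylpent-4-ynoate
Product: 11 ethyl (3S)-3-formyl-3-methylpent-4-enoate
Conditions: H2 (1 atm), Pd/CaCO3 poisoned with Pb(OAc)2, quinoline, EtOAc, rt, stopped after one equivalent of H2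
Reagents that add atoms: none
Why: Lindlar semihydrogenation reduces the terminal alkyne to the vinyl group on C10 and stops there, and the aldehyde, which has no α-hydrogen, can neither enolise nor move into conjugation.

Step 7
Reactants: 11 ethyl (3S)-3-formyl-3-methylpent-4-enoate; 12 ethyltriphenylphosphonium iodide
Product: 13 ethyl (3S)-3-[(1Z)-2-iodoprop-1-en-1-yl]-3-methylpent-4-enoate
Conditions: 12, n-BuLi, THF, rt; I2, −78 °C; NaN(SiMe3)2, −20 °C; then 11, −78 → −20 °C
Reagents that add atoms: iodine II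
Why: The Stork–Zhao olefination with the α-iodo ylide Ph3P=C(I)CH3 is a kinetically controlled Wittig reaction of a non-stabilised ylide that places iodine cis to the aldehyde-derived carbon, which gives the Z-configured C5=C4 iodoalkene.

Step 8
Reactants: 13 ethyl (3S)-3-[(1Z)-2-iodoprop-1-en-1-yl]-3-methylpent-4-enoate
Product: 15 (3S)-3-[(1Z)-2-iodoprop-1-en-1-yl]-3-methylpent-4-enal, via aluminium hemiacetal 14 (not isolated)
Conditions: iBu2AlH, CH2Cl2, −78 °C; MeOH, then aq. potassium sodium tartrate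
Reagents that add atoms: none
Why: Partial ester reduction with iBu2AlH at low temperature stops at the tetrahedral aluminium hemiacetal, which releases the C8 aldehyde on work-up, while the alkenyl iodide is inert.

Step 9
Reactants: 16 (S)-citramalic acid
Product: 17 (2S)-2-methylbutane-1,2,4-triol
Conditions: BH3·SMe2, B(OMe)3, THF, 0 °C → rt; MeOH quench
Reagents that add atoms: none
Why: Borane reduces both carboxylic acid groups to primary alcohols and does not touch the tertiary carbinol centre C11, which is taken from the chiral pool.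

Step 10
Reactants: 17 (2S)-2-methylbutane-1,2,4-triol
Product: 18 2-[(4S)-2,2,4-trimethyl-1,3-dioxolan-4-yl]ethan-1-ol
Conditions: 2,2-dimethoxypropane, acetone, TsOH·H2O (cat.), rt; Et3N
Reagents that add atoms: 2,2-dimethoxypropane COC(C)(C)OC
Why: Acetonide formation under equilibrating acid catalysis favours the five-membered dioxolane on the 1,2-diol over the six-membered dioxane and leaves the C6 hydroxyl free.

Step 11
Reactants: 18 2-[(4S)-2,2,4-trimethyl-1,3-dioxolan-4-yl]ethan-1-ol
Product: 20 [(4S)-2,2,4-trimethyl-1,3-dioxolan-4-yl]acetic acid, via aldehyde 19 (not isolated)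
Conditions: TEMPO (cat.), NaOCl (cat.), NaClO2, MeCN/aq. NaH2PO4–Na2HPO4 buffer (pH 6.7), 35 °C
Reagents that add atoms: sodium chlorite [Na+].[O-]Cl=O
Why: The TEMPO-catalysed oxidation with chlorite as terminal oxidant takes the primary alcohol through the aldehyde to the acid at near-neutral pH, at which the acetonide is stable.

Step 12
Reactants: 20 [(4S)-2,2,4-trimethyl-1,3-dioxolan-4-yl]acetic acid; 21 (4S)-4-benzyl-1,3-oxazolidin-2-one
Product: 23 (4S)-4-benzyl-3-{[(4S)-2,2,4-trimethyl-1,3-dioxolan-4-yl]acetyl}-1,3-oxazolidin-2-one, via mixed anhydride 22 (not isolated)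
Conditions: PivCl, Et3N, THF, −20 °C; then 21, LiCl, −20 °C → rt
Reagents that add atoms: none
Why: N-Acylation of the oxazolidinone through the mixed pivalic anhydride, with LiCl and Et3N as mild activators, takes place at the unhindered acyl carbon and needs no strong base.

Step 13
Reactants: 23 imide; 15 (3S)-3-[(1Z)-2-iodoprop-1-en-1-yl]-3-methylpent-4-enal
Product: 26 (4S)-4-benzyl-3-{(2R,3R,5S)-3-hydroxy-5-[(1Z)-2-iodoprop-1-en-1-yl]-5-methyl-2-[(4S)-2,2,4-trimethyl-1,3-dioxolan-4-yl]hept-6-enoyl}-1,3-oxazolidin-2-one, via boron enolate 24 (not isolated), via boron aldolate 25 (not isolated)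
Conditions: Bu2BOTf, iPr2NEt, CH2Cl2, 0 °C; then 15, −78 → 0 °C; aq. NaH2PO4–Na2HPO4 buffer (pH 7), MeOH, H2O2, 0 °C
Reagents that add atoms: none
Why: In this Evans syn aldol reaction the Z-configured dibutylboron enolate adds to the aldehyde through a Zimmerman–Traxler chair on the enolate face away from the benzyl group, so that the (S)-auxiliary sets C7 and C8 syn and in the required absolute sense while C10 and C11 are carried in unchanged.

Step 14
Reactants: 26 aldol adduct
Product: 27 C8-O-tert-butyldimethylsilyl ether of 26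
Conditions: TBSOTf, 2,6-lutidine, CH2Cl2, −78 → 0 °C
Reagents that add atoms: tert-butyldimethylsilyl triflate CC(C)(C)[Si](C)(C)OS(=O)(=O)C(F)(F)F
Why: Silylation of the hindered secondary alcohol with the silyl triflate and a hindered pyridine base is fast at low temperature and is compatible with the imide, the acetonide and the alkenyl iodide.

Step 15
Reactants: 27 silyl ether
Product: 28 (2R,3R,5S)-3-[(tert-butyldimethylsilyl)oxy]-5-[(1Z)-2-iodoprop-1-en-1-yl]-5-methyl-2-[(4S)-2,2,4-trimethyl-1,3-dioxolan-4-yl]hept-6-en-1-ol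
Conditions: LiBH4, H2O (1 equiv), Et2O, 0 °C
Reagents that add atoms: none
Why: Reductive cleavage of the N-acyl oxazolidinone with LiBH4 delivers the C6 primary alcohol and the recoverable auxiliary without epimerising C7, and the silyl ether, the acetonide and the alkenyl iodide are not reduced.

Step 16
Reactants: 28 iodo alcohol; 29 2-(iodomethyl)-4,4,5,5-tetramethyl-1,3,2-dioxaborolane
Product: 30 (2R,3R,5S)-3-[(tert-butyldimethylsilyl)oxy]-5-methyl-5-[(1Z)-2-methyl-3-(4,4,5,5-tetramethyl-1,3,2-dioxaborolan-2-yl)prop-1-en-1-yl]-2-[(4S)-2,2,4-trimethyl-1,3-dioxolan-4-yl]hept-6-en-1-ol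
Conditions: 29, Zn dust (activated with BrCH2CH2Br and Me3SiCl), THF, rt; then 28, Pd(PPh3)4 (5 mol %), THF, 40 °C, zinc reagent in excess
Reagents that add atoms: none
Why: The Negishi cross-coupling of the alkenyl iodide with the (pinacolatoboryl)methylzinc iodide made from 29 proceeds with retention of the alkene geometry, so that the CH2B group takes the place of iodine cis to C10 and the Z-allylboronate results, and alkylzinc halides used in excess tolerate the free hydroxyl.

Step 17
Reactants: 30 allylboronate alcohol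
Product: 31 (2R,3R,5S)-3-[(tert-butyldimethylsilyl)oxy]-5-methyl-5-[(1Z)-2-methyl-3-(4,4,5,5-tetramethyl-1,3,2-dioxaborolan-2-yl)prop-1-en-1-yl]-2-[(4S)-2,2,4-trimethyl-1,3-dioxolan-4-yl]hept-6-enal
Conditions: Dess–Martin periodinane, pyridine, CH2Cl2, 0 °C → rt; rapid filtration through a short pad of silica gel, used at once
Reagents that add atoms: none
Why: The Dess–Martin oxidation converts the primary alcohol into the C6 aldehyde under buffered, non-basic conditions that should neither epimerise C7 nor eliminate the β-silyloxy group and that leave the allylboronate intact.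

Step 18
Reactants: 31 allylboronate aldehyde
Product: 33 (1R,2R,3S,5R,6R)-5-[(tert-butyldimethylsilyl)oxy]-3-ethenyl-3-methyl-2-(prop-1-en-2-yl)-6-[(4S)-2,2,4-trimethyl-1,3-dioxolan-4-yl]cyclohexan-1-ol, via pinacol borate 32 (not isolated)
Conditions: toluene (0.02 M), 70 °C; then aq. NaHCO3 work-up
Reagents that add atoms: none
Why: The aldehyde oxygen binds to boron and, inside the resulting six-membered chair array of B, O, C6, C5, C4 and C3, the γ-carbon C5 adds to C6 while the double bond moves to C4=C3, which is the intramolecular version of the thermal allylboration of aldehydes by pinacol allylboronates, known for ω-oxo allylboronates that give 2-alkenylcycloalkanols. The cyclohexane C5–C10 closes in a 6-exo-trig mode onto the carbonyl group. The relative configuration of the new centres C5 and C6 is fixed by the Z geometry of the boronate, because with C7 equatorial on C6 in the allylboration chair the cis substituent C10 must be axial on C5, and this cis-fused pair of chairs gives the C6 oxygen and the C5 isopropenyl group cis. Their sense relative to C7, C8 and C10 is fixed by the chair of the forming carbocycle in which the C7 dioxolanyl group, the C8 silyloxy group and the C10 methyl group are equatorial: the dioxolanyl group is then anti to the incoming C5 (the Felkin–Anh arrangement at C7), the carbonyl oxygen becomes axial and the C4 unit equatorial, both on the ring face of the C10 vinyl group as in the target. The step needs γ-regioselectivity, which the closed transition state guarantees, and facial selectivity, which rests on this chair and must tolerate a 1,3-diaxial contact of the C10 vinyl group with the C6 oxygen. As the reaction is thermal and uses no added Lewis acid, the silyl ether and the acetonide should survive, and since C12 is still a protected CH2O group there is no ester that could lactonise early and no β-acyloxy group that could be eliminated from the aldehyde.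

Step 19
Reactants: 33 cyclohexanol
Product: 34 (1R,2R,3S,5R,6R)-5-[(tert-butyldimethylsilyl)oxy]-6-[(2S)-1,2-dihydroxypropan-2-yl]-3-ethenyl-3-methyl-2-(prop-1-en-2-yl)cyclohexan-1-ol
Conditions: AcOH/THF/H2O (3:1:1), 40 °C
Reagents that add atoms: none
Why: Mild aqueous acid hydrolyses the terminal acetonide, while the hindered secondary silyl ether and the two alkenes are stable under these conditions.

Step 20
Reactants: 34 triol
Product: 37 (3S,3aR,4R,6S,7R,7aR)-4-[(tert-butyldimethylsilyl)oxy]-6-ethenyl-3-hydroxy-3,6-dimethyl-7-(prop-1-en-2-yl)hexahydro-1-benzofuran-2(3H)-one, via hydroxy aldehyde 35 (not isolated), via hydroxy acid 36 (not isolated)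
Conditions: TEMPO (cat.), NaOCl (cat.), NaClO2, MeCN/aq. NaH2PO4–Na2HPO4 buffer (pH 6.7), 35 °C; acidification to pH 3; then PPTS (cat.), CH2Cl2, rt
Reagents that add atoms: sodium chlorite [Na+].[O-]Cl=O
Why: The TEMPO/chlorite oxidation is selective for the primary C12 alcohol over the hindered secondary C6 alcohol and takes 1,2-diols to α-hydroxy acids without C–C cleavage, and the resulting γ-hydroxy acid, whose C6 hydroxyl is cis to C11 on the ring, should close to the cis-fused γ-lactone on acidification.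

Step 21
Reactants: 37 hydroxy lactone
Product: 38 (3S,3aR,4R,6S,7R,7aR)-4-[(tert-butyldimethylsilyl)oxy]-6-ethenyl-3,6-dimethyl-2-oxo-7-(prop-1-en-2-yl)octahydro-1-benzofuran-3-yl acetate
Conditions: Ac2O, DMAP, Et3N, CH2Cl2, rt → 40 °C
Reagents that add atoms: acetic anhydride CC(=O)OC(C)=O
Why: DMAP-catalysed acylation with excess anhydride acetylates the tertiary C11 alcohol, the only free hydroxyl group, with retention because no bond to C11 is broken.

Step 22
Reactants: 38 silyl ether acetate
Product: 39 (3S,3aS,4R,6S,7R,7aR)-6-ethenyl-4-hydroxy-3,6-dimethyl-2-oxo-7-(prop-1-en-2-yl)octahydro-1-benzofuran-3-yl acetate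
Conditions: HF·pyridine, pyridine, THF, 0 °C → rt
Reagents that add atoms: none
Why: Buffered fluoride cleaves the silicon–oxygen bond at C8 without hydrolysing the lactone or the tertiary acetate and without acyl migration.

Step 23
Reactants: 39 hydroxy lactone acetate; 40 3-methylbut-3-enoic acid
Product: 41 (3S,3aS,4R,6S,7R,7aR)-3-(acetyloxy)-6-ethenyl-3,6-dimethyl-2-oxo-7-(prop-1-en-2-yl)octahydro-1-benzofuran-4-yl 3-methylbut-3-enoate (CNP0106639.1)
Conditions: N,N'-diisopropylcarbodiimide, DMAP (0.1 equiv), CH2Cl2, 0 °C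
Reagents that add atoms: none
Why: Steglich esterification of the equatorial C8 alcohol at low temperature with only catalytic DMAP should acylate without moving the β,γ-double bond of the acid into conjugation.

**Compound list**

1 | (2E)-3-methylpent-2-en-4-yn-1-ol | C#C/C(C)=C/CO | starting material
2 | (2E)-3-methylpent-2-en-4-ynal | C#C/C(C)=C/C=O | intermediate
3 | bromomagnesium (3E)-4-methylhex-3-en-5-yn-2-olate, racemic (not isolated) | C#C/C(C)=C/C(C)O[Mg]Br | intermediate
4 | rac-(3E)-4-methylhex-3-en-5-yn-2-yl acetate | C#C/C(C)=C/C(C)OC(C)=O | intermediate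
5 | (2R,3E)-4-methylhex-3-en-5-yn-2-ol | C#C/C(C)=C/[C@@H](C)O | intermediate
6 | triethyl orthoacetate | CCOC(C)(OCC)OCC | starting material
7 | (2R,3E)-2-[(1-ethoxyethenyl)oxy]-4-methylhex-3-en-5-yne, ketene acetal (not isolated) | C#C/C(C)=C/[C@@H](C)OC(=C)OCC | intermediate
8 | ethyl (3R,4E)-3-ethynyl-3-methylhex-4-enoate | CCOC(=O)C[C@@](C)(C#C)/C=C/C | intermediate
9 | 1,2,4-trioxolane (ozonide) of the C4=C5 double bond of 8, configuration at the quaternary carbon retained (not isolated) | CCOC(=O)C[C@@](C)(C#C)C1OOC(C)O1 | intermediate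
10 | ethyl (3S)-3-formyl-3-methylpent-4-ynoate | CCOC(=O)C[C@@](C)(C#C)C=O | intermediate
11 | ethyl (3S)-3-formyl-3-methylpent-4-enoate | CCOC(=O)C[C@@](C)(C=C)C=O | intermediate
12 | ethyltriphenylphosphonium iodide | CC[P+](c1ccccc1)(c1ccccc1)c1ccccc1.[I-] | starting material
13 | ethyl (3S)-3-[(1Z)-2-iodoprop-1-en-1-yl]-3-methylpent-4-enoate | CCOC(=O)C[C@@](C)(C=C)/C=C(/C)I | intermediate
14 | diisobutylaluminium hemiacetal of ester 13 (not isolated) | CCOC(O[Al](CC(C)C)CC(C)C)C[C@@](C)(C=C)/C=C(/C)I | intermediate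
15 | (3S)-3-[(1Z)-2-iodoprop-1-en-1-yl]-3-methylpent-4-enal | O=CC[C@@](C)(C=C)/C=C(/C)I | intermediate
16 | (S)-citramalic acid, (2S)-2-hydroxy-2-methylbutanedioic acid | C[C@](O)(CC(=O)O)C(=O)O | starting material
17 | (2S)-2-methylbutane-1,2,4-triol | C[C@](O)(CCO)CO | intermediate
18 | 2-[(4S)-2,2,4-trimethyl-1,3-dioxolan-4-yl]ethan-1-ol | C[C@]1(CCO)COC(C)(C)O1 | intermediate
19 | [(4S)-2,2,4-trimethyl-1,3-dioxolan-4-yl]acetaldehyde (not isolated) | C[C@]1(CC=O)COC(C)(C)O1 | intermediate
20 | [(4S)-2,2,4-trimethyl-1,3-dioxolan-4-yl]acetic acid | C[C@]1(CC(=O)O)COC(C)(C)O1 | intermediate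
21 | (4S)-4-benzyl-1,3-oxazolidin-2-one | O=C1N[C@@H](Cc2ccccc2)CO1 | starting material
22 | mixed anhydride of acid 20 with pivalic acid (not isolated) | C[C@]1(CC(=O)OC(=O)C(C)(C)C)COC(C)(C)O1 | intermediate
23 | (4S)-4-benzyl-3-{[(4S)-2,2,4-trimethyl-1,3-dioxolan-4-yl]acetyl}-1,3-oxazolidin-2-one | C[C@]1(CC(=O)N2[C@@H](Cc3ccccc3)COC2=O)COC(C)(C)O1 | intermediate
24 | Z-configured dibutylboron enolate of imide 23 (not isolated) | C[C@]1(/C=C(\OB(CCCC)CCCC)N2[C@@H](Cc3ccccc3)COC2=O)COC(C)(C)O1 | intermediate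
25 | C8-O-dibutylboryl derivative of aldol adduct 26 (not isolated) | O=C1OC[C@H](Cc2ccccc2)N1C(=O)[C@@H]([C@@]3(C)COC(C)(C)O3)[C@H](OB(CCCC)CCCC)C[C@@](C)(C=C)/C=C(/C)I | intermediate
26 | (4S)-4-benzyl-3-{(2R,3R,5S)-3-hydroxy-5-[(1Z)-2-iodoprop-1-en-1-yl]-5-methyl-2-[(4S)-2,2,4-trimethyl-1,3-dioxolan-4-yl]hept-6-enoyl}-1,3-oxazolidin-2-one | O=C1OC[C@H](Cc2ccccc2)N1C(=O)[C@@H]([C@@]3(C)COC(C)(C)O3)[C@H](O)C[C@@](C)(C=C)/C=C(/C)I | intermediate
27 | (4S)-4-benzyl-3-{(2R,3R,5S)-3-[(tert-butyldimethylsilyl)oxy]-5-[(1Z)-2-iodoprop-1-en-1-yl]-5-methyl-2-[(4S)-2,2,4-trimethyl-1,3-dioxolan-4-yl]hept-6-enoyl}-1,3-oxazolidin-2-one | O=C1OC[C@H](Cc2ccccc2)N1C(=O)[C@@H]([C@@]3(C)COC(C)(C)O3)[C@H](O[Si](C)(C)C(C)(C)C)C[C@@](C)(C=C)/C=C(/C)I | intermediate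
28 | (2R,3R,5S)-3-[(tert-butyldimethylsilyl)oxy]-5-[(1Z)-2-iodoprop-1-en-1-yl]-5-methyl-2-[(4S)-2,2,4-trimethyl-1,3-dioxolan-4-yl]hept-6-en-1-ol | OC[C@@H]([C@@]1(C)COC(C)(C)O1)[C@H](O[Si](C)(C)C(C)(C)C)C[C@@](C)(C=C)/C=C(/C)I | intermediate
29 | 2-(iodomethyl)-4,4,5,5-tetramethyl-1,3,2-dioxaborolane | ICB1OC(C)(C)C(C)(C)O1 | starting material
30 | (2R,3R,5S)-3-[(tert-butyldimethylsilyl)oxy]-5-methyl-5-[(1Z)-2-methyl-3-(4,4,5,5-tetramethyl-1,3,2-dioxaborolan-2-yl)prop-1-en-1-yl]-2-[(4S)-2,2,4-trimethyl-1,3-dioxolan-4-yl]hept-6-en-1-ol | OC[C@@H]([C@@]1(C)COC(C)(C)O1)[C@H](O[Si](C)(C)C(C)(C)C)C[C@@](C)(C=C)/C=C(/C)CB2OC(C)(C)C(C)(C)O2 | intermediate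
31 | (2R,3R,5S)-3-[(tert-butyldimethylsilyl)oxy]-5-methyl-5-[(1Z)-2-methyl-3-(4,4,5,5-tetramethyl-1,3,2-dioxaborolan-2-yl)prop-1-en-1-yl]-2-[(4S)-2,2,4-trimethyl-1,3-dioxolan-4-yl]hept-6-enal | O=C[C@@H]([C@@]1(C)COC(C)(C)O1)[C@H](O[Si](C)(C)C(C)(C)C)C[C@@](C)(C=C)/C=C(/C)CB2OC(C)(C)C(C)(C)O2 | intermediate
32 | C6-O-(pinacolatoboryl) derivative of cyclohexanol 33 (not isolated) | C=C[C@]1(C)C[C@@H](O[Si](C)(C)C(C)(C)C)[C@H]([C@@]2(C)COC(C)(C)O2)[C@H](OB3OC(C)(C)C(C)(C)O3)[C@@H]1C(=C)C | intermediate
33 | (1R,2R,3S,5R,6R)-5-[(tert-butyldimethylsilyl)oxy]-3-ethenyl-3-methyl-2-(prop-1-en-2-yl)-6-[(4S)-2,2,4-trimethyl-1,3-dioxolan-4-yl]cyclohexan-1-ol | C=C[C@]1(C)C[C@@H](O[Si](C)(C)C(C)(C)C)[C@H]([C@@]2(C)COC(C)(C)O2)[C@H](O)[C@@H]1C(=C)C | intermediate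
34 | (1R,2R,3S,5R,6R)-5-[(tert-butyldimethylsilyl)oxy]-6-[(2S)-1,2-dihydroxypropan-2-yl]-3-ethenyl-3-methyl-2-(prop-1-en-2-yl)cyclohexan-1-ol | C=C[C@]1(C)C[C@@H](O[Si](C)(C)C(C)(C)C)[C@H]([C@](C)(O)CO)[C@H](O)[C@@H]1C(=C)C | intermediate
35 | triol 34 with C12 oxidised to the aldehyde, (2S)-2-hydroxy-1-oxopropan-2-yl side chain (not isolated) | C=C[C@]1(C)C[C@@H](O[Si](C)(C)C(C)(C)C)[C@H]([C@](C)(O)C=O)[C@H](O)[C@@H]1C(=C)C | intermediate
36 | triol 34 with C12 oxidised to the carboxylic acid, (2S)-2-hydroxypropanoic acid side chain (not isolated) | C=C[C@]1(C)C[C@@H](O[Si](C)(C)C(C)(C)C)[C@H]([C@](C)(O)C(=O)O)[C@H](O)[C@@H]1C(=C)C | intermediate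
37 | (3S,3aR,4R,6S,7R,7aR)-4-[(tert-butyldimethylsilyl)oxy]-6-ethenyl-3-hydroxy-3,6-dimethyl-7-(prop-1-en-2-yl)hexahydro-1-benzofuran-2(3H)-one | C=C[C@]1(C)C[C@@H](O[Si](C)(C)C(C)(C)C)[C@H]2[C@H](OC(=O)[C@@]2(C)O)[C@@H]1C(=C)C | intermediate
38 | (3S,3aR,4R,6S,7R,7aR)-4-[(tert-butyldimethylsilyl)oxy]-6-ethenyl-3,6-dimethyl-2-oxo-7-(prop-1-en-2-yl)octahydro-1-benzofuran-3-yl acetate | C=C[C@]1(C)C[C@@H](O[Si](C)(C)C(C)(C)C)[C@H]2[C@H](OC(=O)[C@@]2(C)OC(C)=O)[C@@H]1C(=C)C | intermediate
39 | (3S,3aS,4R,6S,7R,7aR)-6-ethenyl-4-hydroxy-3,6-dimethyl-2-oxo-7-(prop-1-en-2-yl)octahydro-1-benzofuran-3-yl acetate | C=C[C@]1(C)C[C@@H](O)[C@H]2[C@H](OC(=O)[C@@]2(C)OC(C)=O)[C@@H]1C(=C)C | intermediate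
40 | 3-methylbut-3-enoic acid | C=C(C)CC(=O)O | starting material
41 | (3S,3aS,4R,6S,7R,7aR)-3-(acetyloxy)-6-ethenyl-3,6-dimethyl-2-oxo-7-(prop-1-en-2-yl)octahydro-1-benzofuran-4-yl 3-methylbut-3-enoate, CNP0106639.1 | C=C[C@]1(C)C[C@@H](OC(=O)CC(=C)C)[C@H]2[C@H](OC(=O)[C@@]2(C)OC(C)=O)[C@@H]1C(=C)C | target

**Step count**

Total: 23 steps. Longest linear sequence: 19 steps (steps 1–8 and 13–23); the imide 23 is made in 4 steps (9–12) from (S)-citramalic acid.

**Steps most likely to fail**

1. Step 18 (ring-closing allylboration). The addition of C5, a γ-carbon next to the quaternary C10, may be slow, so that the β-silyloxy aldehyde epimerises at C7 or eliminates before it closes; the facial selection may also be eroded by the 1,3-diaxial contact between the C10 vinyl group and the incoming carbonyl oxygen. Fallback: setting out from iodo alcohol 28, a Pd(PPh3)4-catalysed Negishi coupling with Me3SiCH2ZnCl in THF would give (2R,3R,5S)-3-[(tert-butyldimethylsilyl)oxy]-5-methyl-5-[(1Z)-2-methyl-3-(trimethylsilyl)prop-1-en-1-yl]-2-[(4S)-2,2,4-trimethyl-1,3-dioxolan-4-yl]hept-6-en-1-ol F1. Dess–Martin oxidation with pyridine buffer would give the corresponding hept-6-enal F2. BF3·OEt2 in CH2Cl2 at −78 °C would then close the ring by an intramolecular Hosomi–Sakurai reaction through an open, synclinal transition state, which is governed by the Felkin preference at C7 and not by a boron-bound chair; this comes back to the route at cyclohexanol 33.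

2. Step 16 (Negishi coupling with the borylmethylzinc reagent). Oxidative addition and transmetalation at the iodide cis to the quaternary carbon may be slow, the zinc reagent may be consumed by protonolysis at the free hydroxyl, and the Z geometry may be partly lost. Fallback: setting out from iodo alcohol 28, a Miyaura borylation (bis(pinacolato)diboron, PdCl2(PPh3)2, PPh3, KOPh, toluene, 50 °C) would give (2R,3R,5S)-3-[(tert-butyldimethylsilyl)oxy]-5-methyl-5-[(1E)-2-(4,4,5,5-tetramethyl-1,3,2-dioxaborolan-2-yl)prop-1-en-1-yl]-2-[(4S)-2,2,4-trimethyl-1,3-dioxolan-4-yl]hept-6-en-1-ol F3, in which boron is cis to C10. A Matteson homologation with LiCH2Cl (from BrCH2Cl and n-BuLi, THF, −78 °C → rt, one extra equivalent for the hydroxyl) would insert the CH2 group into the C–B bond with retention of the alkene geometry; this comes back to the route at allylboronate alcohol 30.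

3. Step 7 (Stork–Zhao olefination). The bulky α-iodo ylide may add slowly to the aldehyde on the quaternary carbon, so that the ylide decomposes and the Z selectivity is eroded. Fallback: setting out from aldehyde 11, a Ramirez olefination (CBr4, PPh3, CH2Cl2, 0 °C) would give ethyl (3S)-3-(2,2-dibromoethenyl)-3-methylpent-4-enoate F4. A trans-selective Negishi monomethylation (MeZnCl, PdCl2(DPEphos), THF) would replace the bromine trans to C10 and give ethyl (3S)-3-[(1Z)-2-bromoprop-1-en-1-yl]-3-methylpent-4-enoate F5. A copper-catalysed halogen exchange (CuI, NaI, N,N'-dimethylethylenediamine, dioxane, 110 °C) with retention of geometry comes back to the route at iodoalkene 13.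

Further compounds
F1 | step 18 | (2R,3R,5S)-3-[(tert-butyldimethylsilyl)oxy]-5-methyl-5-[(1Z)-2-methyl-3-(trimethylsilyl)prop-1-en-1-yl]-2-[(4S)-2,2,4-trimethyl-1,3-dioxolan-4-yl]hept-6-en-1-ol | OC[C@@H]([C@@]1(C)COC(C)(C)O1)[C@H](O[Si](C)(C)C(C)(C)C)C[C@@](C)(C=C)/C=C(/C)C[Si](C)(C)C
F2 | step 18 | (2R,3R,5S)-3-[(tert-butyldimethylsilyl)oxy]-5-methyl-5-[(1Z)-2-methyl-3-(trimethylsilyl)prop-1-en-1-yl]-2-[(4S)-2,2,4-trimethyl-1,3-dioxolan-4-yl]hept-6-enal | O=C[C@@H]([C@@]1(C)COC(C)(C)O1)[C@H](O[Si](C)(C)C(C)(C)C)C[C@@](C)(C=C)/C=C(/C)C[Si](C)(C)C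
F3 | step 16 | (2R,3R,5S)-3-[(tert-butyldimethylsilyl)oxy]-5-methyl-5-[(1E)-2-(4,4,5,5-tetramethyl-1,3,2-dioxaborolan-2-yl)prop-1-en-1-yl]-2-[(4S)-2,2,4-trimethyl-1,3-dioxolan-4-yl]hept-6-en-1-ol | OC[C@@H]([C@@]1(C)COC(C)(C)O1)[C@H](O[Si](C)(C)C(C)(C)C)C[C@@](C)(C=C)/C=C(/C)B2OC(C)(C)C(C)(C)O2
F4 | step 7 | ethyl (3S)-3-(2,2-dibromoethenyl)-3-methylpent-4-enoate | CCOC(=O)C[C@@](C)(C=C)C=C(Br)Br
F5 | step 7 | ethyl (3S)-3-[(1Z)-2-bromoprop-1-en-1-yl]-3-methylpent-4-enoate | CCOC(=O)C[C@@](C)(C=C)/C=C(/C)Br
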